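The synthesis rests on disconnecting the enamine bond between the ring nitrogen (N4) and the enamine carbon C9a, a bond shared by the pyrrolidine and azepine rings. In the key step a primary amine at C3 condenses with a C9a ketone on the six-membered carbocycle (ring B) to close the pyrroline. The imine nitrogen is then alkylated by a 4-chlorobutyl chain on C9 to close the azepine, and loss of the C9 proton gives the tetrasubstituted enamine. The step exploits the quaternary, lactone-bearing C1 next to C9a, which leaves C9 as the only site for enamine formation. The precursor is a fully substituted cyclohexanone carrying the fused lactone, the Boc-amino lactone side chain and the chlorobutyl chain.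

Key step: step 15

Remark on locants (used for every compound): N4 is the ring nitrogen; C1 the quaternary carbon bearing the lactone oxygen O1; C2 and C3 the pyrrolidine carbons; C5–C8 the azepine CH2 groups; C9 and C9a the enamine carbons (C9a on nitrogen); C10 bears the ethyl group; C11 bears oxygen O11; C12, C13 (methyl-bearing) and C14 (carbonyl) belong to the fused lactone; C18–C21 form the side-chain lactone (C18 on oxygen, C20 methyl-bearing). Ring B is the carbocycle C1–C12–C11–C10–C9–C9a; α is the face of ring B that carries O11, β the opposite face.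

Assumption: enantiopure silyloxy enone 9 is taken as a purchasable building block.

Step 1
Reactants: 1 (R)-Garner aldehyde; 2 ethyl 2-(bromomethyl)acrylate
Product: 5 methylene lactone oxazolidine, via allylzinc bromide 3 (not isolated), via hydroxy ester 4 (not isolated)
Conditions: Zn dust, THF/sat. aq. NH4Cl, 0 °C to rt; then PPTS (cat.), toluene, 60 °C
Reagents that add atoms: none
Why: Zinc-mediated Barbier allylation of the α-amino aldehyde should follow Felkin–Anh (non-chelation) control by the N,O-acetonide and set C18 anti to the C3 nitrogen, after which the γ-hydroxy ester lactonises under mild acid to the α-methylene-γ-butyrolactone.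

Step 2
Reactants: 5 methylene lactone oxazolidine
Product: 6 cis-methyl lactone oxazolidine
Conditions: H2 (1 atm), Pd/C, EtOAc, rt
Reagents that add atoms: none
Why: Heterogeneous hydrogenation of the exocyclic methylene should deliver hydrogen to the lactone face opposite the bulky C18 substituent, which sets C20 with the methyl cis to that substituent.

Step 3
Reactants: 6 cis-methyl lactone oxazolidine
Product: 7 Boc-amino alcohol
Conditions: TsOH·H2O (cat.), MeOH, rt
Reagents that add atoms: none
Why: Acid-catalysed transketalisation in methanol cleaves the N,O-acetonide while the Boc group and the γ-lactone survive.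

Step 4
Reactants: 7 Boc-amino alcohol
Product: 8 Boc-amino iodide
Conditions: I2, PPh3, imidazole, CH2Cl2, 0 °C to rt
Reagents that add atoms: iodine, II
Why: Appel-type iodination converts the primary alcohol into the primary iodide by displacement at C2 only, so the C3 stereocentre is not touched.

Step 5
Reactants: 9 (S)-4-silyloxycyclohexenone; 10 1-chloro-4-iodobutane
Product: 12 trisubstituted cyclohexanone, via lithium enolate 11 (not isolated)
Conditions: EtLi (2 equiv), CuI, Et2O, −40 °C (gives Et2CuLi); 9, −78 °C; then HMPA, 10 (excess), −78 to −20 °C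
Reagents that add atoms: lithium diethylcuprate, [Li+].CC[Cu-]CC
Why: Conjugate addition of the Gilman cuprate should occur anti to the γ-silyloxy group and set C10 (ethyl β), and the regiodefined enolate is then alkylated at C9 by the iodide end of 10, trans to the ethyl group (tandem conjugate addition–enolate alkylation).

Step 6
Reactants: 12 trisubstituted cyclohexanone
Product: 14 C1=C12 enone, via silyl enol ether 13 (not isolated)
Conditions: LiN(iPr)2, Me3SiCl, THF, −78 °C; then Pd(OAc)2 (1.05 equiv), MeCN, rt
Reagents that add atoms: none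
Why: Kinetic deprotonation at the unsubstituted α-carbon C1 and silylation give the less substituted silyl enol ether, which undergoes Saegusa–Ito dehydrogenation to the enone.

Step 7
Reactants: 14 C1=C12 enone
Product: 15 α-iodoenone
Conditions: I2, pyridine, CH2Cl2, 0 °C to rt
Reagents that add atoms: iodine, II
Why: Pyridine-mediated α-iodination of the enone (conjugate addition of pyridine, iodination of the enolate, elimination) places iodine on C1.

Step 8
Reactants: 15 α-iodoenone
Product: 16 iodo allylic alcohol
Conditions: (R)-2-methyl-CBS-oxazaborolidine (20 mol %), BH3·SMe2, THF, −20 °C; MeOH quench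
Reagents that add atoms: none
Why: Corey–Bakshi–Shibata reduction under catalyst control, with the iodovinyl carbon as the large group, should deliver hydride to the β face of the carbonyl and set the C9a hydroxyl α (cis to O11).

Step 9
Reactants: 16 iodo allylic alcohol; 17 triethyl orthoacetate
Product: 19 ethyl ester, via ketene acetal 18 (not isolated)
Conditions: 17 (excess), propionic acid (cat.), 140 °C, removal of EtOH
Reagents that add atoms: none
Why: Johnson–Claisen rearrangement through the mixed ketene acetal transfers chirality suprafacially from the C9a oxygen to C12, which sets the acetate side chain α at C12 (cis to O11) and moves the alkene to C1=C9a.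

Step 10
Reactants: 19 ethyl ester
Product: 23 acrylic acid, via Mannich base 20 (not isolated), via methiodide 21 (not isolated), via acrylate ester 22 (not isolated)
Conditions: LiN(iPr)2, THF, −78 °C; CH2=NMe2+ I−, −78 °C to rt; then MeI, rt; then LiOH, THF/H2O, 40 °C; 1 M HCl
Reagents that add atoms: Eschenmoser's salt (N,N-dimethylmethyleneiminium iodide), C=[N+](C)C.[I-]; lithium hydroxide, [Li+].[OH-]
Why: Aminomethylation of the ester enolate, quaternisation and hydroxide-induced β-elimination (Mannich methylenation) install the C13 methylene, and the same hydroxide saponifies the ethyl ester.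

Step 11
Reactants: 8 Boc-amino iodide; 23 acrylic acid
Product: 25 coupled acid, via alkylzinc iodide 24 (not isolated)
Conditions: 8, Zn dust, DMF, rt; 23, NaH (1 equiv), DMF, 0 °C; then Pd2(dba)3 (2.5 mol %), SPhos (5 mol %), rt to 40 °C; 1 M HCl work-up
Reagents that add atoms: none
Why: Zinc insertion into the primary iodide gives a carbamate-stabilised alkylzinc iodide (Jackson-type reagent) that undergoes Pd-catalysed Negishi coupling with the vinyl iodide at C1, the acid being masked as its sodium carboxylate.

Step 12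
Reactants: 25 coupled acid
Product: 27 hydroxy methylene lactone, via epoxy acid 26 (not isolated)
Conditions: mCPBA, CH2Cl2, 0 °C to rt
Reagents that add atoms: 3-chloroperoxybenzoic acid, O=C(OO)c1cccc(Cl)c1
Why: Prilezhaev epoxidation should occur on the β face, anti to the two α allylic substituents at C9 and C12, and the carboxylic acid then opens the epoxide at the tertiary carbon C1 with inversion (5-exo), which sets C1 with O1 α and leaves the C9a hydroxyl β.

Step 13
Reactants: 27 hydroxy methylene lactone
Product: 28 hydroxy methyl lactone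
Conditions: H2 (1 atm), RhCl(PPh3)3 (10 mol %), benzene/EtOH, rt
Reagents that add atoms: none
Why: Homogeneous hydrogenation of the exocyclic methylene should take place from the convex face of the cis-fused lactone, away from C11 and its silyloxy group, which sets C13 with the methyl cis to C11.

Step 14
Reactants: 28 hydroxy methyl lactone
Product: 29 keto lactone
Conditions: Dess–Martin periodinane, CH2Cl2, rt
Reagents that add atoms: none
Why: Dess–Martin oxidation converts the secondary C9a alcohol into the ketone under non-basic conditions that leave both lactones and C13 untouched.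

Step 15
Reactants: 29 keto lactone
Product: 33 silyl-protected enamine, via amine salt 30 (not isolated), via cyclic imine 31 (not isolated), via iminium chloride 32 (not isolated)
Conditions: TFA, CH2Cl2, 0 °C; evaporate; then K2CO3, NaI (20 mol %), 4 Å MS, MeCN, rt to 70 °C
Reagents that add atoms: none
Why: Acidolysis of the Boc group liberates the C3 amine, which adds to the C9a ketone (5-exo-trig) and dehydrates to the 1-pyrroline 31, forming the N4–C9a bond; the imine nitrogen is then alkylated by the chlorobutyl chain on C9 (7-exo-tet, iodide catalysis) to the bicyclic iminium 32, which loses the C9 proton to give the tetrasubstituted enamine. The closest known reaction type is the cyclodehydration of γ-amino ketones to 1-pyrrolines followed by intramolecular imine N-alkylation to bicyclic enamines, as used for indolizidine and pyrrolizidine skeletons. No new stereocentre is formed: C9 becomes trigonal and C1, C3, C10–C13, C18 and C20 are not touched. The step needs the amine to condense with the ketone faster than it attacks the side-chain lactone, N-alkylation in preference to C-alkylation at C9, and a single enamine regioisomer. Five-membered ketimine formation is fast and removes the N–H nucleophile, the neutral imine reacts through nitrogen, and because C1 is quaternary the iminium can only deprotonate at C9.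

Step 16
Reactants: 33 silyl-protected enamine
Product: 34 target CNP0154902.3
Conditions: HF·pyridine, THF/pyridine, 0 °C to rt; aq. NaHCO3
Reagents that add atoms: none
Why: Fluoride-mediated cleavage of the silyl ether releases the C11 hydroxyl under buffered acidic conditions in which the enamine is only reversibly protonated and is regenerated on basic work-up.

Compound list

1 | tert-butyl (4R)-4-formyl-2,2-dimethyl-1,3-oxazolidine-3-carboxylate ((R)-Garner aldehyde) | O=C[C@H]1COC(C)(C)N1C(=O)OC(C)(C)C | starting material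
2 | ethyl 2-(bromomethyl)prop-2-enoate | C=C(CBr)C(=O)OCC | starting material
3 | [2-(ethoxycarbonyl)prop-2-en-1-yl]zinc bromide | C=C(C[Zn]Br)C(=O)OCC | intermediate
4 | tert-butyl (4R)-4-[(1S)-3-(ethoxycarbonyl)-1-hydroxybut-3-en-1-yl]-2,2-dimethyl-1,3-oxazolidine-3-carboxylate (anti adduct) | O1C[C@@H](N(C(=O)OC(C)(C)C)C1(C)C)[C@@H](O)CC(=C)C(=O)OCC | intermediate
5 | tert-butyl (4R)-2,2-dimethyl-4-[(2S)-4-methylidene-5-oxooxolan-2-yl]-1,3-oxazolidine-3-carboxylate | O1C[C@@H](N(C(=O)OC(C)(C)C)C1(C)C)[C@@H]1CC(=C)C(=O)O1 | intermediate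
6 | tert-butyl (4R)-2,2-dimethyl-4-[(2S,4S)-4-methyl-5-oxooxolan-2-yl]-1,3-oxazolidine-3-carboxylate | O1C[C@@H](N(C(=O)OC(C)(C)C)C1(C)C)[C@@H]1C[C@H](C)C(=O)O1 | intermediate
7 | tert-butyl N-[(1R)-2-hydroxy-1-[(2S,4S)-4-methyl-5-oxooxolan-2-yl]ethyl]carbamate | OC[C@@H](NC(=O)OC(C)(C)C)[C@@H]1C[C@H](C)C(=O)O1 | intermediate
8 | tert-butyl N-[(1S)-2-iodo-1-[(2S,4S)-4-methyl-5-oxooxolan-2-yl]ethyl]carbamate (C2 iodide; C3, C18, C20 arranged as in the target) | IC[C@@H](NC(=O)OC(C)(C)C)[C@@H]1C[C@H](C)C(=O)O1 | intermediate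
9 | (4S)-4-[(tert-butyldimethylsilyl)oxy]cyclohex-2-en-1-one | O=C1C=C[C@@H](O[Si](C)(C)C(C)(C)C)CC1 | starting material
10 | 1-chloro-4-iodobutane | ClCCCCI | starting material
11 | lithium C9=C9a enolate of the conjugate adduct (C10 ethyl β, O11 silyl ether α) | CC[C@H]1C=C([O-])CC[C@@H]1O[Si](C)(C)C(C)(C)C.[Li+] | intermediate
12 | (2S,3S,4S)-4-[(tert-butyldimethylsilyl)oxy]-2-(4-chlorobutyl)-3-ethylcyclohexan-1-one (C9 chain α, C10 ethyl β, O11 α) | CC[C@H]1[C@H](CCCCCl)C(=O)CC[C@@H]1O[Si](C)(C)C(C)(C)C | intermediate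
13 | trimethylsilyl enol ether of 12 towards C1 (C1=C9a) | CC[C@H]1[C@H](CCCCCl)C(O[Si](C)(C)C)=CC[C@@H]1O[Si](C)(C)C(C)(C)C | intermediate
14 | 4-[(tert-butyldimethylsilyl)oxy]-6-(4-chlorobutyl)-5-ethylcyclohex-2-en-1-one (C9a ketone, C1=C12; C9 chain α, C10 ethyl β, O11 α) | CC[C@H]1[C@H](CCCCCl)C(=O)C=C[C@@H]1O[Si](C)(C)C(C)(C)C | intermediate
15 | 2-iodo derivative of 14 (iodine on C1) | CC[C@H]1[C@H](CCCCCl)C(=O)C(I)=C[C@@H]1O[Si](C)(C)C(C)(C)C | intermediate
16 | 2-iodocyclohex-2-en-1-ol from 15 with the C9a hydroxyl α (cis to O11) | CC[C@H]1[C@H](CCCCCl)[C@H](O)C(I)=C[C@@H]1O[Si](C)(C)C(C)(C)C | intermediate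
17 | triethyl orthoacetate | CC(OCC)(OCC)OCC | starting material
18 | mixed ketene acetal of 16 (C9a–O–C(=CH2)OEt) | CC[C@H]1[C@H](CCCCCl)[C@H](OC(=C)OCC)C(I)=C[C@@H]1O[Si](C)(C)C(C)(C)C | intermediate
19 | ethyl 2-(ring B)acetate: C12 side chain α, C1(I)=C9a alkene, C9 chain α, C10 ethyl β, O11 silyl ether α | CC[C@H]1[C@H](CCCCCl)C=C(I)[C@H](CC(=O)OCC)[C@@H]1O[Si](C)(C)C(C)(C)C | intermediate
20 | α-(dimethylaminomethyl) ester from 19 (both C13 epimers) | CC[C@H]1[C@H](CCCCCl)C=C(I)[C@H](C(CN(C)C)C(=O)OCC)[C@@H]1O[Si](C)(C)C(C)(C)C | intermediate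
21 | trimethylammonium iodide of 20 | CC[C@H]1[C@H](CCCCCl)C=C(I)[C@H](C(C[N+](C)(C)C)C(=O)OCC)[C@@H]1O[Si](C)(C)C(C)(C)C.[I-] | intermediate
22 | ethyl 2-(ring B)prop-2-enoate (C13 methylene) | CC[C@H]1[C@H](CCCCCl)C=C(I)[C@H](C(=C)C(=O)OCC)[C@@H]1O[Si](C)(C)C(C)(C)C | intermediate
23 | 2-(ring B)prop-2-enoic acid (C13 methylene, C1 iodide) | CC[C@H]1[C@H](CCCCCl)C=C(I)[C@H](C(=C)C(=O)O)[C@@H]1O[Si](C)(C)C(C)(C)C | intermediate
24 | alkylzinc iodide from 8 (zinc on C2) | I[Zn]C[C@@H](NC(=O)OC(C)(C)C)[C@@H]1C[C@H](C)C(=O)O1 | intermediate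
25 | Negishi product: acrylic acid 23 with the Boc-amino lactone side chain on C1 in place of iodine | CC[C@H]1[C@H](CCCCCl)C=C(C[C@@H](NC(=O)OC(C)(C)C)[C@@H]2C[C@H](C)C(=O)O2)[C@H](C(=C)C(=O)O)[C@@H]1O[Si](C)(C)C(C)(C)C | intermediate
26 | β-epoxide (C1–C9a) of 25 | CC[C@H]1[C@H](CCCCCl)[C@H]2O[C@@]2(C[C@@H](NC(=O)OC(C)(C)C)[C@@H]3C[C@H](C)C(=O)O3)[C@H](C(=C)C(=O)O)[C@@H]1O[Si](C)(C)C(C)(C)C | intermediate
27 | cis-fused O1–C14 lactone with C13 methylene, O1 α, C2 β, C9a hydroxyl β | CC[C@H]1[C@H](CCCCCl)[C@@H](O)[C@]2(C[C@@H](NC(=O)OC(C)(C)C)[C@@H]3C[C@H](C)C(=O)O3)OC(=O)C(=C)[C@@H]2[C@@H]1O[Si](C)(C)C(C)(C)C | intermediate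
28 | 13-methyl lactone from 27 (C13 methyl cis to C11), C9a hydroxyl β | CC[C@H]1[C@H](CCCCCl)[C@@H](O)[C@]2(C[C@@H](NC(=O)OC(C)(C)C)[C@@H]3C[C@H](C)C(=O)O3)OC(=O)[C@H](C)[C@@H]2[C@@H]1O[Si](C)(C)C(C)(C)C | intermediate
29 | C9a ketone from 28 (precursor of the key step) | CC[C@H]1[C@H](CCCCCl)C(=O)[C@]2(C[C@@H](NC(=O)OC(C)(C)C)[C@@H]3C[C@H](C)C(=O)O3)OC(=O)[C@H](C)[C@@H]2[C@@H]1O[Si](C)(C)C(C)(C)C | intermediate
30 | C3 ammonium trifluoroacetate from 29 | CC[C@H]1[C@H](CCCCCl)C(=O)[C@]2(C[C@@H]([NH3+])[C@@H]3C[C@H](C)C(=O)O3)OC(=O)[C@H](C)[C@@H]2[C@@H]1O[Si](C)(C)C(C)(C)C.[O-]C(=O)C(F)(F)F | intermediate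
31 | 1-pyrroline (cyclic imine N4=C9a) with the chlorobutyl chain on C9 | CC[C@H]1[C@H](CCCCCl)C2=N[C@@H]([C@@H]4C[C@H](C)C(=O)O4)C[C@]23OC(=O)[C@H](C)[C@@H]3[C@@H]1O[Si](C)(C)C(C)(C)C | intermediate
32 | bicyclic iminium chloride (N4=C9a, N4–C5 closed, C9–H) | CC[C@H]1[C@H]2C3=[N+](CCCC2)[C@@H]([C@@H]2C[C@H](C)C(=O)O2)C[C@]32OC(=O)[C@H](C)[C@@H]2[C@@H]1O[Si](C)(C)C(C)(C)C.[Cl-] | intermediate
33 | O11 tert-butyldimethylsilyl ether of the target | CC[C@H]1C2=C3N(CCCC2)[C@@H]([C@@H]2C[C@H](C)C(=O)O2)C[C@]32OC(=O)[C@H](C)[C@@H]2[C@@H]1O[Si](C)(C)C(C)(C)C | intermediate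
34 | CNP0154902.3 | CC[C@H]1C2=C3N(CCCC2)[C@@H]([C@@H]2C[C@H](C)C(=O)O2)C[C@]32OC(=O)[C@H](C)[C@@H]2[C@@H]1O | target

Total step count: 16. Longest linear sequence: 12 steps (steps 5 to 16, from 9); the side-chain fragment takes 4 steps (steps 1 to 4).

Steps most likely to fail

Step 15. The liberated primary amine may be lost to aminolysis of the side-chain lactone (O-to-N acyl shift to a six-membered lactam) before it condenses with the hindered ketone. The fallback sets out from 29 and forms the N4–C9a bond while nitrogen is still acylated: heating 29 with PPTS in toluene over 4 Å MS should condense the carbamate N–H with the C9a ketone to the N-Boc 2-pyrroline F1. TFA then removes the Boc group, the N–H enamine tautomerises to the cyclic imine 31, and the route is rejoined there (K2CO3, NaI, MeCN to 33).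

Step 11. The alkylzinc iodide 24 may decompose by β-elimination of the carbamate, or be protonated, before it transmetalates to the hindered vinylpalladium species. The fallback sets out from 8 and 23 and uses boron in place of zinc. Copper-catalysed borylation of 8 (B2pin2, CuI, PPh3, LiOMe, DMF) should give the pinacol boronate F2, and KHF2 in MeOH/H2O converts it into the potassium trifluoroborate F3. Suzuki–Miyaura coupling of F3 with 23 (Pd(OAc)2, RuPhos, K2CO3, toluene/H2O, 80 °C, acidic work-up) tolerates the carboxylate and returns to 25.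

Step 8. Hydride may be delivered to the wrong carbonyl face if the substrate's preference for axial attack overrides the catalyst (mismatched double diastereoselection). The fallback sets out from 15 and uses that preference: Luche reduction (NaBH4, CeCl3·7H2O, MeOH, −78 °C) should give the C9a-epimeric alcohol F4 (hydroxyl β). Mitsunobu inversion with 4-nitrobenzoic acid (PPh3, DIAD, THF) gives the α-configured 4-nitrobenzoate F5, and methanolysis (K2CO3, MeOH) returns to 16.

Further compounds
F1 | step 15 | N-Boc 2-pyrroline (ene-carbamate, N4–C9a closed, C9=C9a) from 29 | CC[C@H]1C(CCCCCl)=C2N(C(=O)OC(C)(C)C)[C@@H]([C@@H]3C[C@H](C)C(=O)O3)C[C@]24OC(=O)[C@H](C)[C@@H]4[C@@H]1O[Si](C)(C)C(C)(C)C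
F2 | step 11 | pinacol boronate from 8 (boron on C2) | CC1(C)OB(C[C@@H](NC(=O)OC(C)(C)C)[C@@H]2C[C@H](C)C(=O)O2)OC1(C)C
F3 | step 11 | potassium trifluoroborate from F2 | [K+].F[B-](F)(F)C[C@@H](NC(=O)OC(C)(C)C)[C@@H]1C[C@H](C)C(=O)O1
F4 | step 8 | C9a epimer of 16 (hydroxyl β) | CC[C@H]1[C@H](CCCCCl)[C@@H](O)C(I)=C[C@@H]1O[Si](C)(C)C(C)(C)C
F5 | step 8 | 4-nitrobenzoate of 16 (C9a oxygen α) | CC[C@H]1[C@H](CCCCCl)[C@H](OC(=O)c2ccc(cc2)[N+](=O)[O-])C(I)=C[C@@H]1O[Si](C)(C)C(C)(C)C
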